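**Retrosynthetic overview**
1. Target ⇐ hydroxyl-directed epoxidation of C8=C9 from the 10α-OH; C6 angelate by esterification; C4 isopropyl carbinol by organocerium addition to a C4 ketone; 5α-H/6α-OH by hydroboration of a C5=C6 alkene; C8 methyl from an ester.
2. ⇐ bicyclic cyclohepta-1,4-diene ester (C5=C6, C8=C9) ⇐ Cope rearrangement of a cis-divinylcyclopropane ⇐ cyclopropanation of an enantiopure 1-methyl-2-vinylcyclopentene silyl ether by a silyloxyvinyl carbenoid (new bonds C7–C8 and C1–C10).
3. Enabling feature: in ring B (C5, C6, C7, C8, C9, C10, C1) the two functionalised units C5–C6 and C8–C9 sit 1,4 across C7H2, and the fully substituted C1 is bonded to carbinol C10. This is the pattern of a cyclohepta-1,4-diene whose C1–C10 bond is the sigmatropic bond, with ring A supplying the C5=C1 half of the diene.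
4. Ring order: ring A (cyclopentane C1–C5) comes with 3-methylcyclopent-2-en-1-one; ring B (cycloheptane) is closed in the key step; the oxirane is put on as a functional group in the last step.
5. Absolute configuration enters by a CBS reduction at C4; this temporary 4β-silyloxy centre steers the cycloaddition and the hydroboration and is later oxidised to the ketone that receives the isopropyl group.

Key step: step 7

Conventions: locants are those of the daucane skeleton of the target (C1 = methyl-bearing quaternary carbon, C4 = isopropyl carbinol carbon, C5 = ring-fusion CH, C6 = angelate carbon, C8/C9 = epoxide carbons, C10 = carbinol carbon next to C1); β is the face of the C1 methyl, α the opposite face.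

Remark: the facial sense of Rh2(S-DOSP)4 is assigned from the accepted model for donor/acceptor carbenoid cyclopropanation of monosubstituted alkenes; if the silyl ether diene reacted in the opposite sense, Rh2(R-DOSP)4 would be used.

**Route**

Step 1
Reactants: 1 3-methylcyclopent-2-en-1-one
Product: 3 2-bromo-3-methylcyclopent-2-en-1-one, via dibromide 2 (not isolated)
Conditions: Br2, CH2Cl2, 0 °C; then Et3N, 0 °C to rt
Reagents that add atoms: bromine BrBr
Why: Bromine addition to the enone followed by amine-induced dehydrobromination (addition–elimination α-bromination of an enone) should give the 2-bromo enone, and no stereocentre remains.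

Step 2
Reactants: 3 2-bromo-3-methylcyclopent-2-en-1-one
Product: 4 (S)-2-bromo-3-methylcyclopent-2-en-1-ol
Conditions: (R)-2-methyl-CBS-oxazaborolidine (10 mol %), BH3·SMe2, THF, −20 °C; then MeOH
Reagents that add atoms: none
Why: CBS reduction, in which the (R)-oxazaborolidine distinguishes the large C(Br)=C side from the CH2 side of this α-bromo enone, should deliver hydride to give the (S)-allylic alcohol.

Step 3
Reactants: 4 (S)-2-bromo-3-methylcyclopent-2-en-1-ol
Product: 5 (S)-[(2-bromo-3-methylcyclopent-2-en-1-yl)oxy]triethylsilane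
Conditions: Et3SiCl, imidazole, CH2Cl2, 0 °C to rt
Reagents that add atoms: chlorotriethylsilane CC[Si](Cl)(CC)CC
Why: Standard silylation of a secondary allylic alcohol, which leaves the stereocentre untouched.

Step 4
Reactants: 5 (S)-[(2-bromo-3-methylcyclopent-2-en-1-yl)oxy]triethylsilane
Product: 6 (S)-triethyl[(3-methyl-2-vinylcyclopent-2-en-1-yl)oxy]silane
Conditions: Bu3SnCH=CH2, Pd(PPh3)4 (5 mol %), toluene, 100 °C
Reagents that add atoms: tributyl(vinyl)stannane C=C[Sn](CCCC)(CCCC)CCCC
Why: Stille coupling of an alkenyl bromide with a vinylstannane under zerovalent palladium catalysis should give the 2-substituted diene without touching the allylic silyl ether or its stereocentre.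

Step 5
Reactants: 7 ethyl diazoacetate; 8 (tert-butyldimethylsilyloxy)acetaldehyde
Product: 9 ethyl 4-[(tert-butyldimethylsilyl)oxy]-2-diazo-3-hydroxybutanoate (racemic)
Conditions: DBU (10 mol %), MeCN, rt
Reagents that add atoms: none
Why: Base-catalysed aldol-type addition of the diazoacetate carbon to the aldehyde; the new carbinol centre forms as a racemate and is removed in step 6.

Step 6
Reactants: 9 ethyl 4-[(tert-butyldimethylsilyl)oxy]-2-diazo-3-hydroxybutanoate
Product: 11 ethyl (E)-4-[(tert-butyldimethylsilyl)oxy]-2-diazobut-3-enoate, via trifluoroacetate 10 (not isolated)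
Conditions: (CF3CO)2O, Et3N, CH2Cl2, 0 °C
Reagents that add atoms: none
Why: Acylation of the β-hydroxyl and amine-promoted elimination (dehydration of a β-hydroxy-α-diazo ester) should give the conjugated vinyldiazo ester, with the E enol ether as the less strained product.

Step 7
Reactants: 6 (S)-triethyl[(3-methyl-2-vinylcyclopent-2-en-1-yl)oxy]silane; 11 ethyl (E)-4-[(tert-butyldimethylsilyl)oxy]-2-diazobut-3-enoate
Product: 13 ethyl (3S,8R,8aS)-8-[(tert-butyldimethylsilyl)oxy]-8a-methyl-3-[(triethylsilyl)oxy]-1,2,3,5,8,8a-hexahydroazulene-6-carboxylate, via cis-divinylcyclopropane 12 (not isolated)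
Conditions: Rh2(S-DOSP)4 (1 mol %), 11 added slowly to 6, hexanes, −40 °C to rt; then toluene, 100 °C
Reagents that add atoms: none
Why: Rh2(S-DOSP)4 converts 11 into a donor/acceptor vinylcarbenoid that cyclopropanates only the monosubstituted vinyl group of 6 (the tetrasubstituted ring alkene is inert) to give cis-divinylcyclopropane 12, which on heating undergoes Cope rearrangement to the cyclohepta-1,4-diene. The closest known reaction type is the tandem cyclopropanation/Cope rearrangement (formal (4+3) cycloaddition) of vinyldiazoacetates with dienes, including 1-vinylcycloalkenes and dienes whose terminus becomes a quaternary carbon. Ring B closes in the [3,3]-sigmatropic step through a boat transition state, the cyclopropane bond C6–C8 breaking while C1–C10 forms, which is a ring expansion of the three-membered ring by four atoms. C1 and C10 are set together: the boat geometry with the E silyloxy group outside places the C10 oxygen trans to the C1 methyl, and the absolute sense follows from the cyclopropane configuration fixed by the chiral catalyst, with the (S)-silyloxy group at C4 on the β face of the cyclopentene acting as a matched element. The step needs attack at the terminal alkene only, a cis arrangement of the two alkenyl groups on the cyclopropane, and a Cope step at a tetrasubstituted terminus with an inside methyl; the first two are secured by the steric and electronic profile of the donor/acceptor carbenoid and the last by heating after the carbenoid stage.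

Step 8
Reactants: 13 ethyl (3S,8R,8aS)-8-[(tert-butyldimethylsilyl)oxy]-8a-methyl-3-[(triethylsilyl)oxy]-1,2,3,5,8,8a-hexahydroazulene-6-carboxylate
Product: 15 ethyl 6α-hydroxy-10α-(tert-butyldimethylsilyloxy)-1β-methyl-4β-(triethylsilyloxy)-5αH-bicyclo[5.3.0]dec-8-ene-8-carboxylate, via alkylborane 14 (not isolated)
Conditions: BH3·SMe2, THF, 0 °C to rt; then H2O2, aq. NaOH, 0 °C
Reagents that add atoms: hydrogen peroxide OO
Why: Hydroboration–oxidation: borane should add syn to the electron-rich C5=C6 bond (the enoate is left) with boron at the less substituted C6 and from the α face, because the β face is closed by the C1 methyl and the allylic 4β-silyloxy group, which sets 5α-H and 6α-OH and hence the trans ring fusion.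

Step 9
Reactants: 15 ethyl 6α-hydroxy-10α-(tert-butyldimethylsilyloxy)-1β-methyl-4β-(triethylsilyloxy)-5αH-bicyclo[5.3.0]dec-8-ene-8-carboxylate
Product: 16 8-(hydroxymethyl)-10α-(tert-butyldimethylsilyloxy)-1β-methyl-4β-(triethylsilyloxy)-5αH-bicyclo[5.3.0]dec-8-en-6α-ol
Conditions: i-Bu2AlH, CH2Cl2, −78 °C
Reagents that add atoms: none
Why: Low-temperature 1,2-reduction of the unsaturated ester by an aluminium hydride gives the primary allylic alcohol and affects no stereocentre.

Step 10
Reactants: 16 8-(hydroxymethyl)-10α-(tert-butyldimethylsilyloxy)-1β-methyl-4β-(triethylsilyloxy)-5αH-bicyclo[5.3.0]dec-8-en-6α-ol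
Product: 18 10α-(tert-butyldimethylsilyloxy)-1β,8-dimethyl-4β-(triethylsilyloxy)-5αH-bicyclo[5.3.0]dec-8-en-6α-ol, via allylic mesylate 17 (not isolated)
Conditions: MsCl, Et3N, THF, −40 °C; then LiEt3BH, −40 to 0 °C
Reagents that add atoms: none
Why: Sulfonylation of the primary allylic alcohol in preference to the hindered secondary C6 alcohol, then SN2 hydride displacement by LiEt3BH (allylic deoxygenation without transposition), should leave the C8 methyl on the intact C8=C9 alkene.

Step 11
Reactants: 18 10α-(tert-butyldimethylsilyloxy)-1β,8-dimethyl-4β-(triethylsilyloxy)-5αH-bicyclo[5.3.0]dec-8-en-6α-ol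
Product: 19 6α-angeloyloxy-10α-(tert-butyldimethylsilyloxy)-1β,8-dimethyl-4β-(triethylsilyloxy)-5αH-bicyclo[5.3.0]dec-8-ene
Conditions: angelic acid, 2,4,6-trichlorobenzoyl chloride, Et3N, toluene, rt; then 18, 75 °C (no DMAP)
Reagents that add atoms: angelic acid C/C=C(/C)C(=O)O
Why: Yamaguchi esterification through the mixed anhydride, run without a nucleophilic catalyst so that the Z (angelate) geometry should not isomerise to the tiglate, acylates the only free hydroxyl with retention at C6.

Step 12
Reactants: 19 6α-angeloyloxy-10α-(tert-butyldimethylsilyloxy)-1β,8-dimethyl-4β-(triethylsilyloxy)-5αH-bicyclo[5.3.0]dec-8-ene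
Product: 20 6α-angeloyloxy-10α-(tert-butyldimethylsilyloxy)-1β,8-dimethyl-5αH-bicyclo[5.3.0]dec-8-en-4β-ol
Conditions: PPTS (cat.), MeOH/CH2Cl2, 0 °C
Reagents that add atoms: none
Why: Mild acid methanolysis (selective silyl ether solvolysis) should cleave the triethylsilyl ether while the more hindered tert-butyldimethylsilyl ether and the ester stay.

Step 13
Reactants: 20 6α-angeloyloxy-10α-(tert-butyldimethylsilyloxy)-1β,8-dimethyl-5αH-bicyclo[5.3.0]dec-8-en-4β-ol
Product: 21 6α-angeloyloxy-10α-(tert-butyldimethylsilyloxy)-1β,8-dimethyl-5αH-bicyclo[5.3.0]dec-8-en-4-one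
Conditions: Dess–Martin periodinane, CH2Cl2, rt
Reagents that add atoms: none
Why: Dess–Martin oxidation of the secondary alcohol under non-basic conditions, chosen so that the β-acyloxy ketone does not eliminate and C5 does not epimerise.

Step 14
Reactants: 21 6α-angeloyloxy-10α-(tert-butyldimethylsilyloxy)-1β,8-dimethyl-5αH-bicyclo[5.3.0]dec-8-en-4-one
Product: 22 6α-angeloyloxy-10α-(tert-butyldimethylsilyloxy)-5αH-dauc-8-en-4β-ol
Conditions: i-PrMgCl, CeCl3, THF, −78 °C
Reagents that add atoms: isopropylmagnesium chloride CC(C)[Mg]Cl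
Why: Organocerium 1,2-addition (weakly basic and carbonyl-selective) should add isopropyl to the ketone faster than it enolises it or attacks the hindered unsaturated ester, from the α face opposite the axial C1 methyl, giving the 4β-hydroxy-4α-isopropyl centre.

Step 15
Reactants: 22 6α-angeloyloxy-10α-(tert-butyldimethylsilyloxy)-5αH-dauc-8-en-4β-ol
Product: 23 6α-angeloyloxy-5αH-dauc-8-ene-4β,10α-diol
Conditions: HF·pyridine, pyridine, THF, 0 °C to rt
Reagents that add atoms: none
Why: Buffered fluoride desilylation should free the C10 allylic alcohol without acyl migration or angelate isomerisation.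

Step 16
Reactants: 23 6α-angeloyloxy-5αH-dauc-8-ene-4β,10α-diol
Product: 24 6α-angeloyloxy-8α,9α-epoxy-5αH-daucane-4β,10α-diol
Conditions: VO(acac)2 (5 mol %), t-BuOOH, CH2Cl2, 0 °C to rt
Reagents that add atoms: tert-butyl hydroperoxide CC(C)(C)OO
Why: Hydroxyl-directed vanadium-catalysed epoxidation: the 10α allylic alcohol binds the metal peroxide and delivers oxygen to the same face of C8=C9, setting the 8α,9α-epoxide, while the electron-poor angelate alkene is not attacked.

**Compound list**
1 | 3-methylcyclopent-2-en-1-one | CC1=CC(=O)CC1 | starting material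
2 | 2,3-dibromo-3-methylcyclopentan-1-one (racemic dibromide) | CC1(Br)CCC(=O)C1Br | intermediate (not isolated)
3 | 2-bromo-3-methylcyclopent-2-en-1-one | CC1=C(Br)C(=O)CC1 | intermediate
4 | (S)-2-bromo-3-methylcyclopent-2-en-1-ol | CC1=C(Br)[C@@H](O)CC1 | intermediate
5 | (S)-[(2-bromo-3-methylcyclopent-2-en-1-yl)oxy]triethylsilane | CC1=C(Br)[C@@H](O[Si](CC)(CC)CC)CC1 | intermediate
6 | (S)-triethyl[(3-methyl-2-vinylcyclopent-2-en-1-yl)oxy]silane | CC1=C(C=C)[C@@H](O[Si](CC)(CC)CC)CC1 | intermediate
7 | ethyl diazoacetate | CCOC(=O)C=[N+]=[N-] | starting material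
8 | (tert-butyldimethylsilyloxy)acetaldehyde | CC(C)(C)[Si](C)(C)OCC=O | starting material
9 | ethyl 4-[(tert-butyldimethylsilyl)oxy]-2-diazo-3-hydroxybutanoate (racemic) | CCOC(=O)C(=[N+]=[N-])C(O)CO[Si](C)(C)C(C)(C)C | intermediate
10 | ethyl 4-[(tert-butyldimethylsilyl)oxy]-2-diazo-3-(trifluoroacetoxy)butanoate (racemic) | CCOC(=O)C(=[N+]=[N-])C(OC(=O)C(F)(F)F)CO[Si](C)(C)C(C)(C)C | intermediate (not isolated)
11 | ethyl (E)-4-[(tert-butyldimethylsilyl)oxy]-2-diazobut-3-enoate | CCOC(=O)C(=[N+]=[N-])/C=C/O[Si](C)(C)C(C)(C)C | intermediate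
12 | ethyl (1R,2S)-1-[(E)-2-[(tert-butyldimethylsilyl)oxy]ethenyl]-2-[(5S)-2-methyl-5-[(triethylsilyl)oxy]cyclopent-1-en-1-yl]cyclopropane-1-carboxylate | CCOC(=O)[C@]1(/C=C/O[Si](C)(C)C(C)(C)C)C[C@H]1C2=C(C)CC[C@@H]2O[Si](CC)(CC)CC | intermediate (not isolated)
13 | ethyl (3S,8R,8aS)-8-[(tert-butyldimethylsilyl)oxy]-8a-methyl-3-[(triethylsilyl)oxy]-1,2,3,5,8,8a-hexahydroazulene-6-carboxylate | CCOC(=O)C1=C[C@@H](O[Si](C)(C)C(C)(C)C)[C@@]2(C)CC[C@H](O[Si](CC)(CC)CC)C2=CC1 | intermediate
14 | ethyl 6α-boranyl-10α-(tert-butyldimethylsilyloxy)-1β-methyl-4β-(triethylsilyloxy)-5αH-bicyclo[5.3.0]dec-8-ene-8-carboxylate | B[C@H]1CC(C(=O)OCC)=C[C@@H](O[Si](C)(C)C(C)(C)C)[C@@]2(C)CC[C@H](O[Si](CC)(CC)CC)[C@H]12 | intermediate (not isolated)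
15 | ethyl 6α-hydroxy-10α-(tert-butyldimethylsilyloxy)-1β-methyl-4β-(triethylsilyloxy)-5αH-bicyclo[5.3.0]dec-8-ene-8-carboxylate | O[C@H]1CC(C(=O)OCC)=C[C@@H](O[Si](C)(C)C(C)(C)C)[C@@]2(C)CC[C@H](O[Si](CC)(CC)CC)[C@H]12 | intermediate
16 | 8-(hydroxymethyl)-10α-(tert-butyldimethylsilyloxy)-1β-methyl-4β-(triethylsilyloxy)-5αH-bicyclo[5.3.0]dec-8-en-6α-ol | O[C@H]1CC(CO)=C[C@@H](O[Si](C)(C)C(C)(C)C)[C@@]2(C)CC[C@H](O[Si](CC)(CC)CC)[C@H]12 | intermediate
17 | primary allylic methanesulfonate of 16 | O[C@H]1CC(COS(C)(=O)=O)=C[C@@H](O[Si](C)(C)C(C)(C)C)[C@@]2(C)CC[C@H](O[Si](CC)(CC)CC)[C@H]12 | intermediate (not isolated)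
18 | 10α-(tert-butyldimethylsilyloxy)-1β,8-dimethyl-4β-(triethylsilyloxy)-5αH-bicyclo[5.3.0]dec-8-en-6α-ol | O[C@H]1CC(C)=C[C@@H](O[Si](C)(C)C(C)(C)C)[C@@]2(C)CC[C@H](O[Si](CC)(CC)CC)[C@H]12 | intermediate
19 | 6α-angeloyloxy-10α-(tert-butyldimethylsilyloxy)-1β,8-dimethyl-4β-(triethylsilyloxy)-5αH-bicyclo[5.3.0]dec-8-ene | C/C=C(/C)C(=O)O[C@H]1CC(C)=C[C@@H](O[Si](C)(C)C(C)(C)C)[C@@]2(C)CC[C@H](O[Si](CC)(CC)CC)[C@H]12 | intermediate
20 | 6α-angeloyloxy-10α-(tert-butyldimethylsilyloxy)-1β,8-dimethyl-5αH-bicyclo[5.3.0]dec-8-en-4β-ol | C/C=C(/C)C(=O)O[C@H]1CC(C)=C[C@@H](O[Si](C)(C)C(C)(C)C)[C@@]2(C)CC[C@H](O)[C@H]12 | intermediate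
21 | 6α-angeloyloxy-10α-(tert-butyldimethylsilyloxy)-1β,8-dimethyl-5αH-bicyclo[5.3.0]dec-8-en-4-one | C/C=C(/C)C(=O)O[C@H]1CC(C)=C[C@@H](O[Si](C)(C)C(C)(C)C)[C@@]2(C)CCC(=O)[C@H]12 | intermediate
22 | 6α-angeloyloxy-10α-(tert-butyldimethylsilyloxy)-5αH-dauc-8-en-4β-ol | C/C=C(/C)C(=O)O[C@H]1CC(C)=C[C@@H](O[Si](C)(C)C(C)(C)C)[C@@]2(C)CC[C@@](O)(C(C)C)[C@H]12 | intermediate
23 | 6α-angeloyloxy-5αH-dauc-8-ene-4β,10α-diol | C/C=C(/C)C(=O)O[C@H]1CC(C)=C[C@@H](O)[C@@]2(C)CC[C@@](O)(C(C)C)[C@H]12 | intermediate
24 | 6α-angeloyloxy-8α,9α-epoxy-5αH-daucane-4β,10α-diol | C/C=C(/C)C(=O)O[C@H]1C[C@@]2(C)O[C@H]2[C@@H](O)[C@@]2(C)CC[C@@](O)(C(C)C)[C@H]12 | target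

**Step count**
Total: 16 steps. Longest linear sequence: 14 steps (steps 1–4 and 7–16); the diazo fragment is made in steps 5–6.

**Steps most likely to fail**

Step 7 (key step). The carbenoid may be consumed by dimerisation or by C–H insertion next to the C4 silyl ether, or the diazo ester may cyclise to a pyrazole, before the hindered, twisted diene traps it. The Cope step may also lag, because the ring methyl points into the boat. The fallback sets out from 11 (with bromide 5 as partner) and comes back at 13. Cyclopropanation of vinylboronic acid pinacol ester, used in excess as an unhindered trap, by 11 with Rh2(S-DOSP)4 in hexanes should give ethyl (1R,2R)-1-[(E)-2-[(tert-butyldimethylsilyl)oxy]ethenyl]-2-(4,4,5,5-tetramethyl-1,3,2-dioxaborolan-2-yl)cyclopropane-1-carboxylate F1. Stereoretentive Suzuki–Miyaura coupling of F1 with alkenyl bromide 5 (Pd(OAc)2, SPhos, K3PO4, toluene/H2O, 90 °C) then makes the C5–C6 bond by cross-coupling instead of carrying it in the diene. This gives cis-divinylcyclopropane 12, which should rearrange on continued heating to 13.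

Step 14. The ketone may enolise with E1cB loss of the angelate, the reagent may attack the ester, or facial selectivity may erode because the 6α-acyloxy group lies near the α face. The fallback sets out from 18 and comes back at 23; it changes the order of events so that the organometallic meets no ester and no acyloxy leaving group. Silylation of 18 (t-BuMe2SiOTf, 2,6-lutidine) gives 6α,10α-bis(tert-butyldimethylsilyloxy)-1β,8-dimethyl-4β-(triethylsilyloxy)-5αH-bicyclo[5.3.0]dec-8-ene F2. Methanolysis (PPTS, MeOH) gives 6α,10α-bis(tert-butyldimethylsilyloxy)-1β,8-dimethyl-5αH-bicyclo[5.3.0]dec-8-en-4β-ol F3, and Dess–Martin oxidation gives 6α,10α-bis(tert-butyldimethylsilyloxy)-1β,8-dimethyl-5αH-bicyclo[5.3.0]dec-8-en-4-one F4. Addition of i-PrMgCl/CeCl3 (THF, −78 °C) gives 6α,10α-bis(tert-butyldimethylsilyloxy)-5αH-dauc-8-en-4β-ol F5, and Bu4NF removes both silyl groups to give 5αH-dauc-8-ene-4β,6α,10α-triol F6. Yamaguchi angeloylation of F6 should then take the equatorial C6 hydroxyl in preference to the axial, neopentyl C10 hydroxyl and the tertiary C4 hydroxyl, giving 23.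

Step 6. Dehydration may give E/Z mixtures, or the electron-rich vinyldiazo ester may lose its silyl group or decompose under the acylating conditions.

**Further compounds**
F1 | step 7 | ethyl (1R,2R)-1-[(E)-2-[(tert-butyldimethylsilyl)oxy]ethenyl]-2-(4,4,5,5-tetramethyl-1,3,2-dioxaborolan-2-yl)cyclopropane-1-carboxylate | CCOC(=O)[C@]1(/C=C/O[Si](C)(C)C(C)(C)C)C[C@H]1B1OC(C)(C)C(C)(C)O1
F2 | step 14 | 6α,10α-bis(tert-butyldimethylsilyloxy)-1β,8-dimethyl-4β-(triethylsilyloxy)-5αH-bicyclo[5.3.0]dec-8-ene | CC(C)(C)[Si](C)(C)O[C@H]1CC(C)=C[C@@H](O[Si](C)(C)C(C)(C)C)[C@@]2(C)CC[C@H](O[Si](CC)(CC)CC)[C@H]12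
F3 | step 14 | 6α,10α-bis(tert-butyldimethylsilyloxy)-1β,8-dimethyl-5αH-bicyclo[5.3.0]dec-8-en-4β-ol | CC(C)(C)[Si](C)(C)O[C@H]1CC(C)=C[C@@H](O[Si](C)(C)C(C)(C)C)[C@@]2(C)CC[C@H](O)[C@H]12
F4 | step 14 | 6α,10α-bis(tert-butyldimethylsilyloxy)-1β,8-dimethyl-5αH-bicyclo[5.3.0]dec-8-en-4-one | CC(C)(C)[Si](C)(C)O[C@H]1CC(C)=C[C@@H](O[Si](C)(C)C(C)(C)C)[C@@]2(C)CCC(=O)[C@H]12
F5 | step 14 | 6α,10α-bis(tert-butyldimethylsilyloxy)-5αH-dauc-8-en-4β-ol | CC(C)(C)[Si](C)(C)O[C@H]1CC(C)=C[C@@H](O[Si](C)(C)C(C)(C)C)[C@@]2(C)CC[C@@](O)(C(C)C)[C@H]12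
F6 | step 14 | 5αH-dauc-8-ene-4β,6α,10α-triol | O[C@H]1CC(C)=C[C@@H](O)[C@@]2(C)CC[C@@](O)(C(C)C)[C@H]12
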